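The colleague who wants a quick number on these flasks has a hunch, set down below as the forecast; the reply follows the fraction left and not the fraction made.

| setting | larch | alder | ash | winter | noon | midnight | spring | dawn |
|---|---|---|---|---|---|---|---|---|
| substrate | 0.020 M | 0.020 M | 0.020 M | 0.012 M | 0.020 M | 0.030 M | 0.020 M | 0.010 M |
| partner | 0.040 M | 0.040 M | 0.044 M | 0.0600 M | 0.0400 M | 0.0600 M | 0.0400 M | 0.0800 M |
| initiator | 0.11 mM | 0.35 mM | 0.20 mM | 0.20 mM | 0.20 mM | 0.30 mM | 0.10 mM | 0.30 mM |
| remark | run made earlier | run made earlier | run made earlier |  |  |  |  |  |
| time |  |  |  | 6.0 min | 6.0 min | 6.0 min | 6.0 min | 6.0 min |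

| run | time / min | target / % | substrate / % |
|---|---|---|---|
| larch | 1.33 | 9.3 | 90.7 |
| larch | 2.50 | 16.3 | 82.9 |
| larch | 4.00 | 24.4 | 73.7 |
| larch | 5.00 | 28.3 | 68.9 |
| larch | 6.00 | 33.2 | 64.0 |
| alder | 0.500 | 7.0 | 92.9 |
| alder | 1.50 | 18.8 | 80.1 |
| alder | 3.00 | 34.8 | 63.4 |
| alder | 4.00 | 43.3 | 53.7 |
| alder | 6.00 | 57.3 | 36.6 |
| ash | 1.33 | 13.8 | 86.2 |
| ash | 2.50 | 24.2 | 74.3 |
| ash | 4.00 | 36.5 | 61.5 |
| ash | 5.00 | 43.1 | 53.8 |
| ash | 6.00 | 49.0 | 46.9 |

(scatter of a reading: 0.3 percentage points)

- the numbers in the tables scatter by 0.3 percentage points (one standard deviation)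

1. all flasks from highest to lowest amount of target, in percent of the substrate charged, at 6.0 min (winter / noon / midnight / spring / dawn)
2. the amount of target, in percent of the substrate charged of the flask you put first, at 6.0 min
3. the amount of target, in percent of the substrate charged of the flask you put last, at 6.0 min

Assume each turn spends one partner per substrate, so the substrate lost in a run gives the partner left. At its last reading the larch run is reckoned to keep 82.0% of its partner, an apparent pseudo-first-order constant of 0.0331 min⁻¹. The alder run is reckoned to keep 68.3%, or 0.0635 min⁻¹, so the constant, as read from these two runs, follows initiator to the power 0.564. The ash run, with more partner, gives 0.0460 min⁻¹, close to the 0.0463 min⁻¹ of that trend.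

The quantity to carry is therefore the partner survival, the fraction of charged partner left at a given time, taken to follow the initiator charge and not the partner charge. For spring's initiator at 6.0 min it is 82.9%. The fraction of substrate used is the fraction of partner used times the partner-to-substrate ratio of the charge. The gap between substrate lost and target found at the last larch reading, spread over half the run as mean age, reads as a target loss of 0.0270 min⁻¹.

This reply's reckoning gives spring 31.6%, noon 44.8% and midnight 54.4%. In winter and dawn substrate is the limiting reagent, reckoned to reach zero at 4.82 min and 2.29 min. Dawn's target is therefore older at the reading, which gives winter 90.8% and dawn 87.7%. The reckoned order is winter, dawn, midnight, noon, spring.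

The forecast reads dawn > winter > midnight > noon > spring, with 83% first and 31.5% last, and says winter and dawn “depend on the poorly determined substrate order”. It differs from this reckoning by putting dawn above winter and by a top figure lower than the one reckoned here for winter.

The flasks give winter > dawn > midnight > noon > spring, with winter at 91.1%, dawn at 88.9% and spring at 31.5%.

    target ⇌ isomer of the product (K = 2.40, k = 3.70 × 10⁻⁴ s⁻¹)
    initiator → 2 initiating radical (k = 0.00150 s⁻¹)
    first chain carrier → ended carrier (k = 3.80 s⁻¹)
    2 second chain carrier → ended chains A (k = 9.90 × 10⁷ M⁻¹ s⁻¹)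
    substrate + initiating radical → capped initiator + first chain carrier (k = 1.10 × 10⁶ M⁻¹ s⁻¹)
    partner + first chain carrier → target + second chain carrier (k = 39000 M⁻¹ s⁻¹)
    2 first chain carrier → ended chains B (k = 5.20 × 10⁸ M⁻¹ s⁻¹)
    substrate + second chain carrier → by-product + first chain carrier (k = 2.20 × 10⁶ M⁻¹ s⁻¹)

Spring keeps 83% of its partner, against the survival of 82.9%. The neighbour flask is spring charged with 0.016 M of partner and read at the same time. The same survival there means 13.7% of the substrate charge used, so 86.3% substrate left and, with the same target share, 12.6% target. That neighbour flask keeps 83% of its partner and holds 86.1% substrate and 12.6% target.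

(All runs are calculated from invented constants, noise included.)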